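## The problem

The target 14 is a flavanone. Ring A is a hexasubstituted benzene (5-OH, 6-CH3, 7-OCH3, 8-CH3) fused through C4a–C8a to ring C, a dihydropyranone (O1, C2, C3, C4=O), and ring B, a 2-methoxy-1,4-benzoquinone, sits on C2. C2 is the only stereocentre, (S), so no other centre can control it and its configuration must come from a catalyst, a reagent or the chiral pool. C2 is also fragile: base opens ring C to the 2'-hydroxychalcone by retro-oxa-Michael reaction, and strong acid ionises the benzylic C2–O1 bond; either path racemises. The quinone is an electrophile and an oxidant and will not survive hydrides, organometallics, amines or Lewis acids, so it has to be unveiled last from a ring B at the phenol level. Ring A carries two oxygens that must end differently, O5 free and hydrogen-bonded to C4=O and O7 methylated; the peri relation of O5 to the carbonyl is the handle for telling them apart. The key step rests on the C3–C4 bond next to the ketone: as a silyl enol ether, C4 is one end of a C4=CH2 olefin on C4a, and C2, already an ether of O1, can carry a vinyl group whose inner carbon is C3, so olefin metathesis closes ring C across C3=C4 without touching C2.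

## Retrosynthesis

**14 to 13 (the quinone C6'=O).** The quinone is removed first because it is the least robust group. It is traced to the 3-hydroxy-4-methoxyphenyl ring of phenol 13, whose OH at C3' has a free para position, C6'. A 2,4,5-trimethoxyphenyl ring with oxidative demethylation was the neighbouring choice, but it puts an ortho alkoxy group next to C2, which makes the benzylic ether more labile, and needs a strong one-electron oxidant beside the electron-rich ring A. The forward reaction must oxidise ring B para to the phenol and leave the chelated, fully substituted ring A phenol alone, in a medium close to neutral.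

**13 to 12 (O5–CH3 and O3'–CH2Ph).** Both phenols are masked in 12, O5 as a methyl ether and O3' as a benzyl ether. This keeps them away from bases, silylating agents and metal catalysts, and lets ring A be made by exhaustive methylation short of the last chelated OH. One Lewis acid should remove both groups: boron bound to C4=O activates only the peri methoxy group, and benzyl ethers fall to the same reagent. The forward step has to leave the 7- and 4'-methyl ethers and the C2–O1 bond intact.

**12 to 11 (C4=O from the enol ether).** The ketone is written as the silyl enol ether 11. Only an O–Si bond is cleaved and C3 is protonated; C3 is a CH2 group, so no stereocentre is made. The step is asked to proceed without a free enolate, which could open ring C.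

**11 to 10 (C3=C4, the key cut).** Cutting the C3=C4 double bond of the 4-silyloxy-2H-chromene 11 gives diene 10, which has a vinyl group on C2 and a 1-silyloxyvinyl group on C4a. Against the classical cut at O1–C2 (oxa-Michael closure of a chalcone), this one forms a carbon–carbon bond away from the stereocentre under neutral conditions, so C2 can be set beforehand in an open-chain ether and kept. The precursor has no ring C and its olefins come from a methyl ketone and an allylic ether. The forward reaction must close a six-membered ring onto a hindered 1,1-disubstituted enol ether faster than the allylic double bond can migrate.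

**10 to 9 (O–Si).** The enol ether comes from methyl ketone 9 by O-silylation. The demand is enolisation that does not ionise the allylic benzylic ether.

**9 to 3 and 7 (O1–C2).** This is the only bond whose formation creates chirality. Cutting it gives phenol 3, used as its sodium salt 8, and the linear cinnamyl carbonate 7. Iridium-catalysed allylic substitution is chosen because it gives the branched ether from an achiral linear carbonate with catalyst control of the new centre. A Mitsunobu reaction of a secondary alcohol that is both benzylic and allylic would ionise, and nucleophilic aromatic substitution is not open to an electron-rich ring A. The forward step must be branched-selective and face-selective with a hindered, chelated aryloxide, and must not let the product re-ionise.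

**7 to 6 to 5 to 4.** The carbonate is traced through alcohol 6 and ester 5 to commercial aldehyde 4. The cuts are the carbonate C–O bond, the ester oxidation level and the C=C bond (Wittig reaction); each step is routine.

**3 to 2 to 1.** The two O–CH3 bonds of 3 lead back to triphenol 2, and its two C–CH3 bonds to commercial 2,4,6-trihydroxyacetophenone 1. Ring A is thus bought as an aromatic ring with the acetyl group in place. The forward steps rely on carbon alkylation of a phloroglucinol anion and on the inertness of the last chelated OH to methylation.

## Roads not taken

**Alternative 1:** The cut is at the two aryl–methyl bonds C6–CH3 and C8–CH3. The skeleton and C2 come from natural (S)-hesperetin A1. After 7-O-methylation, 3'-O-acetylation and double iodination to (S)-3'-O-acetyl-6,8-diiodo-7-O-methylhesperetin A2, a double Stille coupling with tetramethylstannane A3 under Pd(PPh3)4 (zerovalent palladium) would give (S)-3'-O-acetyl-6,8-dimethyl-7-O-methylhesperetin A4. Removal of the acetate would give 13 of the present route.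

- Merits: it is the shortest road, about half the step count of the chosen plan. It needs no asymmetric step, and rings A, B and C are present from the start.
- Weak points: everything rests on the optical purity of A1, whose C2 epimerises by ring opening, so the supply decides the enantiomeric purity of the product. Three phenols must be told apart under basic alkylation, which itself threatens C2. The two couplings take place at positions flanked on both sides by oxygen substituents, where transmetalation from A3 is slow; heating a finished flavanone with a free 5-OH invites protodeiodination to monomethyl products and ring opening.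
- Comparison: in step count this road is clearly better. Against that, the chosen plan sets C2 by a catalyst whose selectivity can be tuned and does not depend on a natural sample, brings in both C-methyl groups in the first step on a cheap achiral compound, and never heats a finished flavanone with base or palladium.

**Alternative 2:** The cut is at O1–C8a and C4–C4a. Ring A arrives as the aryne released from 3,5-dimethoxy-4,6-dimethyl-2-(trimethylsilyl)phenyl triflate A5. C2, C3 and C4 arrive in methyl (S)-3-hydroxy-3-(2,4,5-trimethoxyphenyl)propanoate A6. With CsF the alkoxide of A6 should add at C8a, the aryne carbon remote from the 5-methoxy group, and the aryl anion at C4a should attack the ester to close ring C as (S)-5,7-dimethoxy-6,8-dimethyl-2-(2,4,5-trimethoxyphenyl)chroman-4-one A7.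

- Merits: two bonds and ring C form in one convergent step. The regiochemistry follows the known inductive control by a methoxy group next to an aryne. The stereocentre is made in a simple open-chain ester.
- Weak points: A5 is a hexasubstituted benzene that needs a sequence of its own. The alkoxide of A6 is prone to retro-aldol cleavage and to elimination to the cinnamate, since its benzylic carbon is activated by ortho and para methoxy groups. After O-arylation, the hindered aryl anion may simply be protonated instead of attacking an alkyl ester. In the endgame, oxidative demethylation of ring B with (NH4)2Ce(NO3)6 (tetravalent cerium) must spare the electron-rich ring A, and the 2'-methoxy group makes the C2–O1 bond easier to ionise.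
- Comparison: this road is more convergent and forms more bonds in its key step. The chosen plan sets against it a ring A piece made in two steps, a key step with close precedent in both of its parts, and a ring B without an ortho alkoxy group at C2.

**Alternative 3:** The cut runs through four bonds of ring A: C8–C8a, C7–C8, C5–C6 and C4a–C5. Ring C exists beforehand as (S)-2-(3-benzyloxy-4-methoxyphenyl)-6-(2-diazopropanoyl)-2,3-dihydro-4H-pyran-4-one A8. Irradiation with 1-methoxypropyne A9 would start a Wolff rearrangement to a vinylketene, followed by [2+2] addition of the ynol ether, 4π ring opening and 6π ring closure. The product would be (S)-2-(3-benzyloxy-4-methoxyphenyl)-5-hydroxy-7-methoxy-6,8-dimethylchroman-4-one A10, one debenzylation away from 13.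

- Merits: all six substituents of ring A are placed by the mechanism. O5 emerges free and O7 methylated, so no selective demethylation is needed; in this respect the road is better than the chosen plan.
- Weak points: A8 is a doubly activated enone carrying a diazo ketone. It is long to make, and its C2–O1 bond is β to the ring ketone, so basic diazo transfer threatens ring opening and loss of configuration. The enone chromophore absorbs in competition with the diazo group. A9 is volatile and acid-sensitive and has to be prepared. The annulation must deliver a fully substituted ring from a vinylketene whose olefin is part of an electron-poor vinylogous ester.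
- Comparison: the chosen plan has to accept a Lewis-acid step to tell O5 from O7. Against that it sets a commercial aromatic ring A, no photochemistry on an epimerisable intermediate, and a catalytic key step under neutral conditions.

Key step: step 8

Assumption: the (Sa,Sc,Sc) antipode of the phosphoramidite ligand is taken to deliver the (S)-ether 9, by analogy with the known facial sense for cinnamyl carbonates; if the sense proves opposite, the (Ra,Rc,Rc) ligand is used, both being commercial.

## Route

Step 1
Reactants: 1 2,4,6-trihydroxyacetophenone
Product: 2 2,4,6-trihydroxy-3,5-dimethylacetophenone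
Conditions: MeI (2.2 equiv), NaOMe (3 equiv), MeOH, 0 °C to reflux
Reagents that add atoms: iodomethane, CI
Why: Base-mediated C-alkylation of a phloroglucinol polyanion, whose ring carbons C3 and C5 are soft nucleophiles that take methyl iodide in methanol in preference to the hydrogen-bonded oxygens; keeping MeI near two equivalents limits the dearomatised gem-dimethyl by-product.

Step 2
Reactants: 2 2,4,6-trihydroxy-3,5-dimethylacetophenone
Product: 3 2-hydroxy-4,6-dimethoxy-3,5-dimethylacetophenone
Conditions: Me2SO4 (2.1 equiv), K2CO3, acetone, reflux
Reagents that add atoms: dimethyl sulfate, COS(=O)(=O)OC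
Why: Williamson O-methylation; the para OH and one ortho OH are methylated, while the last ortho OH stays locked in a hydrogen bond to the acetyl carbonyl and resists a slight excess of reagent, the usual selectivity of phloroacetophenones.

Step 3
Reactants: 4 3-benzyloxy-4-methoxybenzaldehyde
Product: 5 ethyl (E)-3-(3-benzyloxy-4-methoxyphenyl)acrylate
Conditions: Ph3P=CHCO2Et (1.2 equiv), toluene, 80 °C
Reagents that add atoms: ethyl (triphenylphosphoranylidene)acetate, CCOC(=O)C=P(c1ccccc1)(c1ccccc1)c1ccccc1
Why: Wittig olefination with a stabilised ylide, which gives the (E)-cinnamate from an aromatic aldehyde under thermodynamic control of the oxaphosphetane.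

Step 4
Reactants: 5 ethyl (E)-3-(3-benzyloxy-4-methoxyphenyl)acrylate
Product: 6 (E)-3-(3-benzyloxy-4-methoxyphenyl)prop-2-en-1-ol
Conditions: i-Bu2AlH (2.5 equiv), CH2Cl2, −78 to 0 °C; aq. KNaC4H4O6
Reagents that add atoms: none
Why: 1,2-Reduction of a conjugated ester to the allylic alcohol by i-Bu2AlH, which does not touch the olefin or the benzyl ether.

Step 5
Reactants: 6 (E)-3-(3-benzyloxy-4-methoxyphenyl)prop-2-en-1-ol
Product: 7 (E)-3-(3-benzyloxy-4-methoxyphenyl)allyl methyl carbonate
Conditions: ClCO2Me, pyridine, CH2Cl2, 0 °C
Reagents that add atoms: methyl chloroformate, COC(=O)Cl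
Why: Acylation of a primary allylic alcohol with a chloroformate; the carbonate is the leaving group needed for the iridium-catalysed substitution.

Step 6
Reactants: 3 2-hydroxy-4,6-dimethoxy-3,5-dimethylacetophenone; 7 (E)-3-(3-benzyloxy-4-methoxyphenyl)allyl methyl carbonate
Product: 9 (S)-1-{2-[1-(3-benzyloxy-4-methoxyphenyl)allyloxy]-4,6-dimethoxy-3,5-dimethylphenyl}ethan-1-one, via sodium 2-acetyl-3,5-dimethoxy-4,6-dimethylphenolate 8 (not isolated)
Conditions: 3 (1.3 equiv), NaH (1.2 equiv), THF, 0 °C; then 7, [Ir(cod)Cl]2 (2 mol%), (Sa,Sc,Sc)-O,O'-(1,1'-binaphthyl-2,2'-diyl) N,N-bis(1-phenylethyl)phosphoramidite (4 mol%, pre-activated with n-PrNH2), THF, 25–40 °C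
Reagents that add atoms: none
Why: Iridium-catalysed asymmetric allylic etherification of a linear cinnamyl carbonate with an alkali aryloxide: the cyclometalated iridium phosphoramidite complex ionises 7 to a 1-arylallyl complex, and the aryloxide attacks the substituted terminus anti to the metal, giving the branched ether. The (S) configuration at C2 is set by the ligand, which fixes the allyl face open to attack; the reaction is stopped at full conversion so that the product does not re-ionise.

Step 7
Reactants: 9 (S)-1-{2-[1-(3-benzyloxy-4-methoxyphenyl)allyloxy]-4,6-dimethoxy-3,5-dimethylphenyl}ethan-1-one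
Product: 10 (S)-1-(3-benzyloxy-4-methoxyphenyl)allyl 2-[1-(tert-butyldimethylsilyloxy)vinyl]-3,5-dimethoxy-4,6-dimethylphenyl ether
Conditions: TBSOTf (1.3 equiv), Et3N (3 equiv), CH2Cl2, −78 to 0 °C
Reagents that add atoms: tert-butyldimethylsilyl trifluoromethanesulfonate, CC(C)(C)[Si](C)(C)OS(=O)(=O)C(F)(F)F
Why: Soft enolisation of an aryl methyl ketone (silyl triflate activation of the carbonyl, deprotonation by the amine); the methyl group is the only enolisable position, and the excess amine keeps the medium basic so that the allylic benzylic ether and C2 are not ionised.

Step 8
Reactants: 10 (S)-1-(3-benzyloxy-4-methoxyphenyl)allyl 2-[1-(tert-butyldimethylsilyloxy)vinyl]-3,5-dimethoxy-4,6-dimethylphenyl ether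
Product: 11 (S)-2-(3-benzyloxy-4-methoxyphenyl)-4-(tert-butyldimethylsilyloxy)-5,7-dimethoxy-6,8-dimethyl-2H-chromene
Conditions: (H2IMes)(PCy3)Cl2Ru=CHPh (second-generation Grubbs catalyst, 5–10 mol%), 1,4-benzoquinone (10–20 mol%), degassed toluene (0.005 M), 40–50 °C, dark, argon sweep
Reagents that add atoms: none
Why: Ring-closing enol ether–olefin metathesis: the ruthenium benzylidene first exchanges with the monosubstituted vinyl group on C2, the only unhindered olefin, to give an alkylidene at C3. This alkylidene adds across the C4=CH2 enol ether in a [2+2] step, the ruthenacyclobutane opens the other way, C3=C4 forms and Ru=CH2 re-enters the cycle with loss of ethylene. The closest known reaction types are the ring-closing metathesis of silyl enol ethers with terminal olefins, as in the closure of N-allyl-2-(1-silyloxyvinyl)anilines to 4-silyloxy-1,2-dihydroquinolines, and the metathesis of ortho-vinylaryl 1-arylallyl ethers to 2-aryl-2H-chromenes. Ring C closes as a six-membered ring (O1, C2, C3, C4, C4a, C8a) by intramolecular metathesis, with the aromatic C4a–C8a bond holding the two olefins cis and within reach and the loss of ethylene driving the closure. No stereocentre is formed; C2, set in step 6, is not a reacting atom and keeps its (S) configuration as long as the double bond does not migrate. The selectivity needed is closure over double-bond migration and over intermolecular metathesis: 1,4-benzoquinone intercepts ruthenium hydrides, high dilution disfavours dimerisation, and the 1,1-disubstituted enol ether cannot homodimerise. Mild temperature and exclusion of light also keep the 2H-chromene from reversible 6π ring opening to an ortho-quinone methide, which would scramble C2. The product is the flavanone in masked form, so C4 is already at the ketone oxidation level.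

Step 9
Reactants: 11 (S)-2-(3-benzyloxy-4-methoxyphenyl)-4-(tert-butyldimethylsilyloxy)-5,7-dimethoxy-6,8-dimethyl-2H-chromene
Product: 12 (S)-2-(3-benzyloxy-4-methoxyphenyl)-5,7-dimethoxy-6,8-dimethylchroman-4-one
Conditions: Bu4NF (1.2 equiv), AcOH (2 equiv), THF, 0 °C
Reagents that add atoms: none
Why: Fluoride cleavage of the O–Si bond of a silyl enol ether with acetic acid present, so that the enolate is protonated at once and cannot open ring C by β-elimination of the aryloxide; C3 becomes a CH2 group and C2 is untouched.

Step 10
Reactants: 12 (S)-2-(3-benzyloxy-4-methoxyphenyl)-5,7-dimethoxy-6,8-dimethylchroman-4-one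
Product: 13 (S)-5-hydroxy-2-(3-hydroxy-4-methoxyphenyl)-7-methoxy-6,8-dimethylchroman-4-one
Conditions: BCl3 (4 equiv), C6HMe5 (3 equiv), CH2Cl2, −78 to 0 °C; MeOH, then aq. NaHCO3
Reagents that add atoms: none
Why: Chelation-directed ether cleavage: boron bound to C4=O activates only the peri 5-methoxy group for loss of chloromethane, and the same Lewis acid removes the benzyl ether, with pentamethylbenzene as a non-basic trap for the benzyl cation. The 7- and 4'-methyl ethers have no chelating neighbour and should survive at low temperature.

Step 11
Reactants: 13 (S)-5-hydroxy-2-(3-hydroxy-4-methoxyphenyl)-7-methoxy-6,8-dimethylchroman-4-one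
Product: 14 (S)-5-hydroxy-7-methoxy-2-(4-methoxy-3,6-dioxocyclohexa-1,4-dien-1-yl)-6,8-dimethylchroman-4-one
Conditions: (KSO3)2NO (2.5 equiv), aq. KH2PO4, acetone/H2O, 0 °C to rt
Reagents that add atoms: potassium nitrosodisulfonate (Fremy's salt), [K+].[K+].[O]N(S(=O)(=O)[O-])S(=O)(=O)[O-]
Why: Teuber oxidation: one equivalent of the nitroxyl radical takes the hydrogen atom of the 3'-OH, a second couples at the free para carbon C6', and loss of imidodisulfonate gives the para-quinone. The ring A phenol is chelated and has no free ring position, and the acidic phosphate buffer guards C2 against base-induced ring opening.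

## Compound list

1 | 2,4,6-trihydroxyacetophenone | CC(=O)c1c(O)cc(O)cc1O | starting material
2 | 2,4,6-trihydroxy-3,5-dimethylacetophenone | CC(=O)c1c(O)c(C)c(O)c(C)c1O | intermediate
3 | 2-hydroxy-4,6-dimethoxy-3,5-dimethylacetophenone | CC(=O)c1c(O)c(C)c(OC)c(C)c1OC | intermediate
4 | 3-benzyloxy-4-methoxybenzaldehyde | COc1ccc(C=O)cc1OCc1ccccc1 | starting material
5 | ethyl (E)-3-(3-benzyloxy-4-methoxyphenyl)acrylate | CCOC(=O)/C=C/c1ccc(OC)c(OCc2ccccc2)c1 | intermediate
6 | (E)-3-(3-benzyloxy-4-methoxyphenyl)prop-2-en-1-ol | OC/C=C/c1ccc(OC)c(OCc2ccccc2)c1 | intermediate
7 | (E)-3-(3-benzyloxy-4-methoxyphenyl)allyl methyl carbonate | COC(=O)OC/C=C/c1ccc(OC)c(OCc2ccccc2)c1 | intermediate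
8 | sodium 2-acetyl-3,5-dimethoxy-4,6-dimethylphenolate | [Na+].[O-]c1c(C)c(OC)c(C)c(OC)c1C(C)=O | intermediate
9 | (S)-1-{2-[1-(3-benzyloxy-4-methoxyphenyl)allyloxy]-4,6-dimethoxy-3,5-dimethylphenyl}ethan-1-one | COc1ccc(cc1OCc1ccccc1)[C@@H](Oc2c(C)c(OC)c(C)c(OC)c2C(C)=O)C=C | intermediate
10 | (S)-1-(3-benzyloxy-4-methoxyphenyl)allyl 2-[1-(tert-butyldimethylsilyloxy)vinyl]-3,5-dimethoxy-4,6-dimethylphenyl ether | COc1ccc(cc1OCc1ccccc1)[C@@H](Oc2c(C)c(OC)c(C)c(OC)c2C(=C)O[Si](C)(C)C(C)(C)C)C=C | intermediate
11 | (S)-2-(3-benzyloxy-4-methoxyphenyl)-4-(tert-butyldimethylsilyloxy)-5,7-dimethoxy-6,8-dimethyl-2H-chromene | COc1ccc(cc1OCc1ccccc1)[C@@H]2C=C(O[Si](C)(C)C(C)(C)C)c3c(OC)c(C)c(OC)c(C)c3O2 | intermediate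
12 | (S)-2-(3-benzyloxy-4-methoxyphenyl)-5,7-dimethoxy-6,8-dimethylchroman-4-one | COc1ccc(cc1OCc1ccccc1)[C@@H]2CC(=O)c3c(OC)c(C)c(OC)c(C)c3O2 | intermediate
13 | (S)-5-hydroxy-2-(3-hydroxy-4-methoxyphenyl)-7-methoxy-6,8-dimethylchroman-4-one | COc1ccc(cc1O)[C@@H]2CC(=O)c3c(O)c(C)c(OC)c(C)c3O2 | intermediate
14 | (S)-5-hydroxy-7-methoxy-2-(4-methoxy-3,6-dioxocyclohexa-1,4-dien-1-yl)-6,8-dimethylchroman-4-one | COC1=CC(=O)C([C@@H]2CC(=O)c3c(O)c(C)c(OC)c(C)c3O2)=CC1=O | target

## Step count and risks

Total step count: 11. Longest linear sequence: 9 steps (4 to 14 through steps 3 to 11). The ring A branch (steps 1 and 2) joins at step 6.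

**Step 8 (key step).** The most likely failure is a slow closure. The enol ether is 1,1-disubstituted and electron-rich, and it is crowded by the 5-methoxy group and the silyl group. The alkylidene formed at the vinyl group may then dimerise by cross-metathesis, or decay to a ruthenium hydride that moves the allylic double bond into conjugation and erases C2. Thermal or photochemical ring opening of the product would have the same effect on C2. The fallback gives up metathesis for a conjugate addition; it sets out from 3 and returns at 12. Condensation of 3 with N,N-dimethylformamide dimethyl acetal should give the enaminone (E)-3-(dimethylamino)-1-(2-hydroxy-4,6-dimethoxy-3,5-dimethylphenyl)prop-2-en-1-one F1, which acid (HCl, CH2Cl2) cyclises to 5,7-dimethoxy-6,8-dimethyl-4H-chromen-4-one F2. Asymmetric 1,4-addition of commercial (3-benzyloxy-4-methoxyphenyl)boronic acid to F2 then forms the C2–C1' bond and gives 12 directly. The catalyst would be Pd(OCOCF3)2 with a chiral pyridine–oxazoline ligand in aqueous 1,2-dichloroethane, with the ligand enantiomer chosen for (S).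

**Step 6.** Three things may go wrong. The aryloxide 8 is hindered on both sides and chelated by its acetyl group, so attack on the allyl complex may be slow. The product carries a good leaving group on an electron-rich allyl unit, so re-ionisation may erode both the enantiomeric purity and the branched selectivity. The ketone enolate may be allylated at carbon. The fallback replaces the intermolecular attack by an intramolecular, decarboxylative one; it sets out from 6 and 3 and returns at 9. Alcohol 6 with 1,1'-carbonyldiimidazole should give (E)-3-(3-benzyloxy-4-methoxyphenyl)allyl 1H-imidazole-1-carboxylate F3. Phenol 3 with catalytic DBU converts F3 into the mixed carbonate 2-acetyl-3,5-dimethoxy-4,6-dimethylphenyl (E)-3-(3-benzyloxy-4-methoxyphenyl)allyl carbonate F4. Treatment of F4 with [CpRu(NCMe)3]PF6 and a chiral pyridine–oxazoline ligand should then ionise the carbonate, expel CO2 and return the aryloxide within the ion pair to the substituted allyl terminus, giving 9.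

**Step 10.** The risks are over-reaction, with loss of the 7- or 4'-methyl ether, and Lewis-acid ionisation of the para-methoxybenzylic C2–O1 bond, which opens ring C and loses the configuration. The fallback separates the two deprotections and uses a milder chelating reagent; it sets out from 12 and returns at 13. Hydrogenolysis of 12 (H2, Pd/C, EtOAc) should give (S)-2-(3-hydroxy-4-methoxyphenyl)-5,7-dimethoxy-6,8-dimethylchroman-4-one F5. MgI2 etherate in toluene/THF at 60 °C should then cleave only the methyl ether of F5 that can form a magnesium chelate with C4=O, giving 13.

**Step 11.** The risks are oxidation at the wrong site (the ring A phenol, or ortho attack at C2' to an ortho-quinone) and a slow reaction of a poorly soluble substrate, which would give time for epimerisation at C2. The fallback changes the oxidation manifold from a stoichiometric nitroxyl radical to catalytic aerobic oxygenation through a cobalt–superoxo species (Co(salen), O2, DMF, rt). It sets out from 13 and ends at 14 without a new intermediate.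

## Further compounds

F1 | step 8 | (E)-3-(dimethylamino)-1-(2-hydroxy-4,6-dimethoxy-3,5-dimethylphenyl)prop-2-en-1-one | CN(C)/C=C/C(=O)c1c(O)c(C)c(OC)c(C)c1OC
F2 | step 8 | 5,7-dimethoxy-6,8-dimethyl-4H-chromen-4-one | O=c1ccoc2c(C)c(OC)c(C)c(OC)c12
F3 | step 6 | (E)-3-(3-benzyloxy-4-methoxyphenyl)allyl 1H-imidazole-1-carboxylate | O=C(OC/C=C/c1ccc(OC)c(OCc2ccccc2)c1)n1ccnc1
F4 | step 6 | 2-acetyl-3,5-dimethoxy-4,6-dimethylphenyl (E)-3-(3-benzyloxy-4-methoxyphenyl)allyl carbonate | CC(=O)c1c(OC(=O)OC/C=C/c2ccc(OC)c(OCc3ccccc3)c2)c(C)c(OC)c(C)c1OC
F5 | step 10 | (S)-2-(3-hydroxy-4-methoxyphenyl)-5,7-dimethoxy-6,8-dimethylchroman-4-one | COc1ccc(cc1O)[C@@H]2CC(=O)c3c(OC)c(C)c(OC)c(C)c3O2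
F0 | step 11 | none | none
A1 | alternative 1 | (S)-hesperetin, (S)-5,7-dihydroxy-2-(3-hydroxy-4-methoxyphenyl)chroman-4-one | COc1ccc(cc1O)[C@@H]2CC(=O)c3c(O)cc(O)cc3O2
A2 | alternative 1 | (S)-3'-O-acetyl-6,8-diiodo-7-O-methylhesperetin | COc1ccc(cc1OC(C)=O)[C@@H]2CC(=O)c3c(O)c(I)c(OC)c(I)c3O2
A3 | alternative 1 | tetramethylstannane | C[Sn](C)(C)C
A4 | alternative 1 | (S)-3'-O-acetyl-6,8-dimethyl-7-O-methylhesperetin | COc1ccc(cc1OC(C)=O)[C@@H]2CC(=O)c3c(O)c(C)c(OC)c(C)c3O2
A5 | alternative 2 | 3,5-dimethoxy-4,6-dimethyl-2-(trimethylsilyl)phenyl trifluoromethanesulfonate | COc1c(C)c(OC)c(C)c(OS(=O)(=O)C(F)(F)F)c1[Si](C)(C)C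
A6 | alternative 2 | methyl (S)-3-hydroxy-3-(2,4,5-trimethoxyphenyl)propanoate | COc1cc(OC)c(cc1OC)[C@@H](O)CC(=O)OC
A7 | alternative 2 | (S)-5,7-dimethoxy-6,8-dimethyl-2-(2,4,5-trimethoxyphenyl)chroman-4-one | COc1cc(OC)c(cc1OC)[C@@H]2CC(=O)c3c(OC)c(C)c(OC)c(C)c3O2
A8 | alternative 3 | (S)-2-(3-benzyloxy-4-methoxyphenyl)-6-(2-diazopropanoyl)-2,3-dihydro-4H-pyran-4-one | COc1ccc(cc1OCc1ccccc1)[C@@H]2CC(=O)C=C(O2)C(=O)C(C)=[N+]=[N-]
A9 | alternative 3 | 1-methoxypropyne | CC#COC
A10 | alternative 3 | (S)-2-(3-benzyloxy-4-methoxyphenyl)-5-hydroxy-7-methoxy-6,8-dimethylchroman-4-one | COc1ccc(cc1OCc1ccccc1)[C@@H]2CC(=O)c3c(O)c(C)c(OC)c(C)c3O2
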